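**Retrosynthetic overview**
1. The target is a heterochiral 5,5′-dimer with one 2R half and one 2S half. Both (Z)-2-methylenoic acid ends are made last, by a two-directional Z-selective olefination of a dialdehyde.
2. Both inner (E)-alkenes and the adjoining chain C–C bonds come from a double Johnson–Claisen [3,3] rearrangement of isopropenyl carbinols grown from the prenyl ends of linalool.
3. Key disconnection: the C5–C5′ biaryl bond forms by [3,3]-sigmatropic rearrangement of a mixed aryl quinone ketal (2R ketal as acceptor, 2S chromanol as donor). This separation of roles enforces R/S cross-coupling.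
4. In each dihydropyran ring the aryl C8a–O bond comes from oxidative dearomatising ketalisation by the linalool tertiary alcohol, so the C2–O bond is never broken. The C4–C4a bond comes from hydroboration and B-alkyl Suzuki coupling of (R)- or (S)-linalool.
5. Ring order: pyran ring of the 2R half, pyran ring of the 2S half, then union of the two bought benzene rings. No ring forms afterwards.

Assumption: the SMILES fixes one C2 as S and the other as R, both inner alkenes as E and both enoic acids as Z, and leaves the biaryl axis open, so the axis is taken as it forms.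

**Step 1**
Reactants: 1 2-bromo-6-methylanisole
Product: 3 3-bromo-4-methoxy-5-methylphenol, via aryl pinacol boronate 2 (not isolated)
Conditions: [Ir(OMe)(cod)]2 (1 mol %), dtbpy (2 mol %), B2pin2 (0.6 equiv), THF, 80 °C; then KHSO5 (as 2KHSO5·KHSO4·K2SO4), acetone/H2O, rt
Reagents that add atoms: bis(pinacolato)diboron, CC1(C)OB(OC1(C)C)B1OC(C)(C)C(C)(C)O1 (boryl group of 2); potassium peroxymonosulfate, [K+].[O-]S(=O)(=O)OO (phenol oxygen of 3)
Why: Sterically governed iridium-catalysed C–H borylation of a 1,2,3-trisubstituted benzene takes the only C–H without an ortho neighbour (para to OMe) and spares C–Br, and oxidation of the C–B bond then gives the phenol, with no stereocentre involved.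

**Step 2**
Reactants: 4 (R)-(−)-linalool; 3 3-bromo-4-methoxy-5-methylphenol
Product: 6 3-[(3R)-3-hydroxy-3,7-dimethyloct-6-en-1-yl]-4-methoxy-5-methylphenol, via B-alkyl-9-BBN adduct 5 (not isolated)
Conditions: 9-BBN-H (1.5 equiv), THF, 0 °C to rt; then 3, PdCl2(dppf) (5 mol %), 3 M aq NaOH, THF, 65 °C
Reagents that add atoms: 9-borabicyclo[3.3.1]nonane, B1C2CCCC1CCC2 (boryl group of 5 only)
Why: 9-BBN-H hydroborates the monosubstituted vinyl group anti-Markovnikov far faster than the trisubstituted alkene, and the B-alkyl Suzuki–Miyaura coupling then makes the C4–C4a bond without touching the purchased carbinol centre (3R kept).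

**Step 3**
Reactants: 6 3-[(3R)-3-hydroxy-3,7-dimethyloct-6-en-1-yl]-4-methoxy-5-methylphenol
Product: 7 (2R)-8a-methoxy-2,8-dimethyl-2-(4-methylpent-3-en-1-yl)-2,3,4,8a-tetrahydro-6H-chromen-6-one
Conditions: PhI(OAc)2 (1.05 equiv), dry MeCN, 0 °C, 20 min
Reagents that add atoms: none
Why: In this oxidative phenol dearomatisation the phenoxenium-type intermediate of the 4-methoxyphenol is trapped at the methoxy-bearing para carbon by the tethered tertiary hydroxyl (six-membered ring), so the aryl C8a–O bond forms while the linalool C2–O bond stays intact (2R kept), and C8a arises as an epimer mixture that is flattened again in step 6.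

**Step 4**
Reactants: 8 (S)-(+)-linalool; 3 3-bromo-4-methoxy-5-methylphenol
Product: 10 3-[(3S)-3-hydroxy-3,7-dimethyloct-6-en-1-yl]-4-methoxy-5-methylphenol, via B-alkyl-9-BBN adduct 9 (not isolated)
Conditions: 9-BBN-H (1.5 equiv), THF, 0 °C to rt; then 3, PdCl2(dppf) (5 mol %), 3 M aq NaOH, THF, 65 °C
Reagents that add atoms: 9-borabicyclo[3.3.1]nonane, B1C2CCCC1CCC2 (boryl group of 9 only)
Why: This is the same chemoselective hydroboration and B-alkyl Suzuki–Miyaura coupling as in step 2, now carrying the purchased 3S centre through unchanged.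

**Step 5**
Reactants: 10 3-[(3S)-3-hydroxy-3,7-dimethyloct-6-en-1-yl]-4-methoxy-5-methylphenol
Product: 12 (2S)-2,8-dimethyl-2-(4-methylpent-3-en-1-yl)chroman-6-ol, via (2S)-8a-methoxy ketal 11 (not isolated)
Conditions: PhI(OAc)2 (1.05 equiv), MeCN, 0 °C; then Zn dust, AcOH, 0 °C to rt (one pot)
Reagents that add atoms: none
Why: Oxidative dearomatising ketalisation as in step 3 is followed by reductive aromatisation, in which acid ionises the untethered methoxy group to the chromanoxylium ion that zinc reduces to the chromanol (the known return of 8a-alkoxychromanones to chromanols), the C2–O bond is never broken (2S kept), and any ring-opened product is simply 10 and is recycled.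

**Step 6**
Reactants: 7 (2R)-8a-methoxy quinone monoketal; 12 (2S)-chroman-6-ol
Product: 15 (2R,2′S)-2,2′,8,8′-tetramethyl-2,2′-bis(4-methylpent-3-en-1-yl)-5,5′-bichroman-6,6′-diol, via mixed aryl ketal 13 (not isolated), via bis-dienone 14 (not isolated)
Conditions: 7 (1.0 equiv), 12 (1.1 equiv), CF3CO2H (20 mol %), 5 Å MS, toluene, 0 °C to rt, under argon
Reagents that add atoms: none
Why: Acid-catalysed exchange of the 8a-methoxy group for the phenol oxygen of 12 gives mixed ketal 13, whose aromatic-Claisen-type [3,3]-sigmatropic rearrangement breaks C8a–OAr and joins C5 to C5′, and double tautomerisation of 14 delivers the 2,2′-biphenol. Three points follow from this: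
- Only 7 can act as acceptor and only 12 as donor, so the R and S halves are cross-coupled.
- Both partners prefer C5, because only that path keeps the C4a=C8a ring-fusion double bond; this is also the position that reacts first in substitutions of 8-methylchroman-6-ols.
- C2 and C2′ are untouched, and the new axis is not controlled.

**Step 7**
Reactants: 15 (2R,2′S)-bichromandiol
Product: 16 (2R,2′S)-6,6′-bis(tert-butyldimethylsilyloxy)-2,2′,8,8′-tetramethyl-2,2′-bis(4-methylpent-3-en-1-yl)-5,5′-bichroman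
Conditions: TBSCl (3 equiv), imidazole (6 equiv), DMF, 40 °C
Reagents that add atoms: tert-butyldimethylsilyl chloride, CC(C)(C)[Si](C)(C)Cl
Why: Imidazole-promoted silylation masks the oxidisable, acidic biphenol for the peracid, aluminium and strong-base steps that follow, with no stereocentre affected.

**Step 8**
Reactants: 16 bis-silyl ether
Product: 17 bis(3,3-dimethyloxiran-2-yl) compound (both prenyl alkenes epoxidised and C2/C2′ unchanged)
Conditions: mCPBA (2.1 equiv), CH2Cl2, 0 °C
Reagents that add atoms: 3-chloroperoxybenzoic acid, O=C(OO)c1cccc(Cl)c1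
Why: Prilezhaev epoxidation of the two nucleophilic trisubstituted alkenes is much faster than attack on the silylated arenes, and the new epoxide carbons form unselectively but are erased in step 10.

**Step 9**
Reactants: 17 bis-epoxide
Product: 18 bis(3-hydroxy-4-methylpent-4-en-1-yl) compound (two isopropenyl carbinols and C2/C2′ unchanged)
Conditions: Al(OiPr)3 (30 mol % per epoxide), toluene, reflux
Reagents that add atoms: none
Why: In this aluminium-alkoxide-catalysed epoxide-to-allylic-alcohol isomerisation, Lewis-acid activation at oxygen and syn removal of a methyl proton open the tertiary C–O bond to give the secondary isopropenyl carbinol, whose configuration is irrelevant because it is destroyed in step 10.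

**Step 10**
Reactants: 18 bis(allylic alcohol)
Product: 20 diethyl (4E,4′E)-7,7′-[(2R,2′S)-6,6′-bis(tert-butyldimethylsilyloxy)-2,2′,8,8′-tetramethyl-5,5′-bichroman-2,2′-diyl]bis(4-methylhept-4-enoate), via bis(ketene acetal) 19 (not isolated)
Conditions: MeC(OEt)3 (excess), EtCO2H (10 mol %), 140 °C, EtOH distilled off
Reagents that add atoms: triethyl orthoacetate, CC(OCC)(OCC)OCC
Why: In the double Johnson–Claisen [3,3]-sigmatropic rearrangement the chair transition state places the chroman-bearing chain equatorial, away from the ethoxy group, which gives each trisubstituted alkene E (typically above 95:5) and adds the two chain carbons.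

**Step 11**
Reactants: 20 bis(ethyl ester)
Product: 21 (4E,4′E)-7,7′-[(2R,2′S)-6,6′-bis(tert-butyldimethylsilyloxy)-2,2′,8,8′-tetramethyl-5,5′-bichroman-2,2′-diyl]bis(4-methylhept-4-enal)
Conditions: iBu2AlH (2.2 equiv), CH2Cl2, −78 °C; MeOH, then aq KNaC4H4O6
Reagents that add atoms: none
Why: In this partial ester reduction the tetrahedral aluminium hemiacetal persists at −78 °C and collapses to the aldehyde only on work-up, with silyl ethers and alkenes inert.

**Step 12**
Reactants: 21 dialdehyde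
Product: 22 diethyl (2Z,2′Z,6E,6′E)-9,9′-[(2R,2′S)-6,6′-bis(tert-butyldimethylsilyloxy)-2,2′,8,8′-tetramethyl-5,5′-bichroman-2,2′-diyl]bis(2,6-dimethylnona-2,6-dienoate)
Conditions: (CF3CH2O)2P(O)CH(CH3)CO2Et (3 equiv), KN(SiMe3)2 (2.9 equiv), 18-crown-6 (8 equiv), THF, −78 °C
Reagents that add atoms: ethyl 2-[bis(2,2,2-trifluoroethoxy)phosphoryl]propanoate, CCOC(=O)C(C)P(=O)(OCC(F)(F)F)OCC(F)(F)F
Why: In the Still–Gennari variant of the Horner–Wadsworth–Emmons olefination the electron-poor phosphonate and the dissociated potassium counter-ion make elimination faster than adduct equilibration, so each aliphatic aldehyde gives the kinetic (Z)-2-methylenoate.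

**Step 13**
Reactants: 22 bis(Z-enoate) bis-silyl ether
Product: 23 (2Z,2′Z,6E,6′E)-9,9′-[(2R,2′S)-6,6′-dihydroxy-2,2′,8,8′-tetramethyl-5,5′-bichroman-2,2′-diyl]bis(2,6-dimethylnona-2,6-dienoic acid)
Conditions: LiOH (20 equiv), degassed THF/MeOH/H2O (2:1:1), 50 °C, under argon; then 1 M HCl to pH 3
Reagents that add atoms: lithium hydroxide, [Li+].[OH-]
Why: Saponification of both esters and hydroxide cleavage of the base-labile aryl silyl ethers occur in one operation, the carboxylates formed resist Z-to-E isomerisation under these mild conditions, and no stereocentre is touched.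

**Compound list**
1 | 2-bromo-6-methylanisole (1-bromo-2-methoxy-3-methylbenzene) | COc1c(C)cccc1Br | starting material
2 | 2-(3-bromo-4-methoxy-5-methylphenyl)-4,4,5,5-tetramethyl-1,3,2-dioxaborolane (not isolated) | COc1c(C)cc(cc1Br)B1OC(C)(C)C(C)(C)O1 | intermediate
3 | 3-bromo-4-methoxy-5-methylphenol | COc1c(C)cc(O)cc1Br | intermediate
4 | (R)-(−)-linalool, (3R)-3,7-dimethylocta-1,6-dien-3-ol | C=C[C@](C)(O)CCC=C(C)C | starting material
5 | 9-BBN adduct of 4, boron on C1, carbinol centre as in 4 (not isolated) | CC(C)=CCC[C@@](C)(O)CCB1C2CCCC1CCC2 | intermediate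
6 | 3-[(3R)-3-hydroxy-3,7-dimethyloct-6-en-1-yl]-4-methoxy-5-methylphenol | COc1c(C)cc(O)cc1CC[C@](C)(O)CCC=C(C)C | intermediate
7 | (2R)-8a-methoxy-2,8-dimethyl-2-(4-methylpent-3-en-1-yl)-2,3,4,8a-tetrahydro-6H-chromen-6-one (C8a epimers) | COC12O[C@](C)(CCC=C(C)C)CCC1=CC(=O)C=C2C | intermediate
8 | (S)-(+)-linalool (coriandrol), (3S)-3,7-dimethylocta-1,6-dien-3-ol | C=C[C@@](C)(O)CCC=C(C)C | starting material
9 | 9-BBN adduct of 8, boron on C1, carbinol centre as in 8 (not isolated) | CC(C)=CCC[C@](C)(O)CCB1C2CCCC1CCC2 | intermediate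
10 | 3-[(3S)-3-hydroxy-3,7-dimethyloct-6-en-1-yl]-4-methoxy-5-methylphenol | COc1c(C)cc(O)cc1CC[C@@](C)(O)CCC=C(C)C | intermediate
11 | (2S)-8a-methoxy-2,8-dimethyl-2-(4-methylpent-3-en-1-yl)-2,3,4,8a-tetrahydro-6H-chromen-6-one (C8a epimers, not isolated) | COC12O[C@@](C)(CCC=C(C)C)CCC1=CC(=O)C=C2C | intermediate
12 | (2S)-2,8-dimethyl-2-(4-methylpent-3-en-1-yl)chroman-6-ol | Cc1cc(O)cc2CC[C@](C)(CCC=C(C)C)Oc12 | intermediate
13 | mixed aryl ketal: the (2R)-chromen-6-one of 7 carrying at C8a the 6-oxy group of the (2S)-chroman 12 in place of OMe (not isolated) | CC(C)=CCC[C@]1(C)CCC2=CC(=O)C=C(C)C2(Oc2cc(C)c3O[C@@](C)(CCC=C(C)C)CCc3c2)O1 | intermediate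
14 | C5–C5′-linked bis(cyclohexa-2,4-dienone), (2R,2′S), C5/C5′ undefined (not isolated) | O=C1C=C(C)C2=C(CC[C@@](C)(CCC=C(C)C)O2)C1C1C(=O)C=C(C)C2=C1CC[C@](C)(CCC=C(C)C)O2 | intermediate
15 | (2R,2′S)-2,2′,8,8′-tetramethyl-2,2′-bis(4-methylpent-3-en-1-yl)-5,5′-bichroman-6,6′-diol | CC(C)=CCC[C@@]1(C)CCc2c(c(C)cc(O)c2-c2c(O)cc(C)c3c2CC[C@@](C)(CCC=C(C)C)O3)O1 | intermediate
16 | 6,6′-bis(TBS) ether of 15 | CC(C)=CCC[C@@]1(C)CCc2c(c(C)cc(O[Si](C)(C)C(C)(C)C)c2-c2c(O[Si](C)(C)C(C)(C)C)cc(C)c3c2CC[C@@](C)(CCC=C(C)C)O3)O1 | intermediate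
17 | bis-epoxide of 16 (each side chain 2-(3,3-dimethyloxiran-2-yl)ethyl, epoxide CH undefined, one C2 R and one S) | CC1(C)OC1CC[C@@]2(C)CCc3c(c(C)cc(O[Si](C)(C)C(C)(C)C)c3-c3c(O[Si](C)(C)C(C)(C)C)cc(C)c4c3CC[C@@](C)(CCC3OC3(C)C)O4)O2 | intermediate
18 | bis(allylic alcohol) (each side chain 3-hydroxy-4-methylpent-4-en-1-yl, carbinol CH undefined, one C2 R and one S) | C=C(C)C(O)CC[C@@]1(C)CCc2c(c(C)cc(O[Si](C)(C)C(C)(C)C)c2-c2c(O[Si](C)(C)C(C)(C)C)cc(C)c3c2CC[C@@](C)(CCC(O)C(C)=C)O3)O1 | intermediate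
19 | bis(1-ethoxyvinyl) ether of 18, the ketene acetal (not isolated) | C=C(C)C(OC(=C)OCC)CC[C@@]1(C)CCc2c(c(C)cc(O[Si](C)(C)C(C)(C)C)c2-c2c(O[Si](C)(C)C(C)(C)C)cc(C)c3c2CC[C@@](C)(CCC(OC(=C)OCC)C(C)=C)O3)O1 | intermediate
20 | bis[(E)-4-methylhept-4-enoic acid ethyl ester], (2R,2′S) | CCOC(=O)CC/C(C)=C/CC[C@@]1(C)CCc2c(c(C)cc(O[Si](C)(C)C(C)(C)C)c2-c2c(O[Si](C)(C)C(C)(C)C)cc(C)c3c2CC[C@@](C)(CC/C=C(\C)CCC(=O)OCC)O3)O1 | intermediate
21 | bis[(E)-4-methylhept-4-enal], (2R,2′S) | O=CCC/C(C)=C/CC[C@@]1(C)CCc2c(c(C)cc(O[Si](C)(C)C(C)(C)C)c2-c2c(O[Si](C)(C)C(C)(C)C)cc(C)c3c2CC[C@@](C)(CC/C=C(\C)CCC=O)O3)O1 | intermediate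
22 | bis[(2Z,6E)-2,6-dimethylnona-2,6-dienoic acid ethyl ester] bis-TBS ether, (2R,2′S) | C/C(=C/CC/C(C)=C/CC[C@@]1(C)CCc2c(c(C)cc(O[Si](C)(C)C(C)(C)C)c2-c2c(O[Si](C)(C)C(C)(C)C)cc(C)c3c2CC[C@@](C)(CC/C=C(\C)CC/C=C(/C)C(=O)OCC)O3)O1)C(=O)OCC | intermediate
23 | CNP0282703.1, (2Z,2′Z,6E,6′E)-9,9′-[(2R,2′S)-6,6′-dihydroxy-2,2′,8,8′-tetramethyl-5,5′-bichroman-2,2′-diyl]bis(2,6-dimethylnona-2,6-dienoic acid) | C/C(=C/CC/C(C)=C/CC[C@@]1(C)CCc2c(c(C)cc(O)c2-c2c(O)cc(C)c3c2CC[C@@](C)(CC/C=C(\C)CC/C=C(/C)C(=O)O)O3)O1)C(=O)O | target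

**Totals**
Total step count: 13. Longest linear sequence: 11 (steps 1, 2, 3, then 6 to 13; the branch through steps 1, 4 and 5 is equally long).

**Three steps most likely to fail**

**Step 6, [3,3] biaryl union.**
The risks are C5 versus C7 attack on either partner, electron transfer between the chromanoxylium ion and 12 that would scramble the R/S roles, and the crowding of a tetra-ortho-substituted bond.
The fallback sets out from 7 and 12 and comes back at 16.
- R half: reduce 7 with Zn/AcOH to the (2R)-chroman-6-ol F1. Iodinate at C5 with the I2–morpholine complex, a phenolate-type iodination that leaves the alkene alone, to get the (2R)-5-iodochroman-6-ol F2. Silylate (TBSCl, imidazole) to the (2R)-5-iodo silyl ether F3.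
- S half: treat 12 in the same way to get the (2S)-5-iodochroman-6-ol F4 and the (2S)-5-iodo silyl ether F5. Convert F5 by iodine–magnesium exchange (iPrMgCl·LiCl, −20 °C) and iPrOBpin into the (2S)-5-pinacol boronate F6.
- Union: Suzuki–Miyaura coupling of F3 and F6 (Pd(OAc)2, SPhos, K3PO4, toluene/H2O, 100 °C) gives 16. Any desilylated product is 15, which also lies on the route.

**Step 3, and the same oxidation inside step 5.**
The risk is that the tertiary hydroxyl is a weak nucleophile for a carbon flanked on both sides, so hydrolysis to the quinone or ortho attack may win.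
The fallback sets out from 4 (and from 8) and comes back at 7 (and at 12).
- Aryl partner: brominate commercial 3-bromo-5-methylanisole para to the methoxy group (NBS, MeCN) to get 1,2-dibromo-5-methoxy-3-methylbenzene F7.
- R series: couple adduct 5 at the less hindered C–Br bond, the one meta to OMe (PdCl2(dppf), aq NaOH, THF, 65 °C), to get the (3R)-bromo alcohol F8. Close the ring by palladium-catalysed intramolecular C–O coupling (Pd(OAc)2, dppf, NaOtBu, toluene, 90 °C), which leaves the carbinol C–O bond untouched, to get the (2R)-6-methoxychroman F9. Demethylate with NaSEt in DMF at 130 °C to the (2R)-chroman-6-ol F1, and oxidise F1 with PhI(OAc)2 in MeOH at 0 °C to 7.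
- S series: starting from adduct 9, the same detour gives the (3S)-bromo alcohol F10, the (2S)-6-methoxychroman F11, and after demethylation 12.

**Step 9, double epoxide isomerisation.**
The risks are slow turnover, ketone formation by hydride shift, and loss of the aryl silyl ethers at reflux.
The fallback sets out from 17 and comes back at 18. Cleave both epoxides with H5IO6 (THF/Et2O, 0 °C) to the bis(3-oxopropyl) dialdehyde F12. Then add CH2=C(CH3)MgBr (THF, −78 °C) to both aldehydes to give 18.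

**Further compounds**
F1 | step 6 | (2R)-2,8-dimethyl-2-(4-methylpent-3-en-1-yl)chroman-6-ol | Cc1cc(O)cc2CC[C@@](C)(CCC=C(C)C)Oc12
F2 | step 6 | (2R)-5-iodo-2,8-dimethyl-2-(4-methylpent-3-en-1-yl)chroman-6-ol | Cc1cc(O)c(I)c2CC[C@@](C)(CCC=C(C)C)Oc12
F3 | step 6 | (2R)-6-(tert-butyldimethylsilyloxy)-5-iodo-2,8-dimethyl-2-(4-methylpent-3-en-1-yl)chroman | Cc1cc(O[Si](C)(C)C(C)(C)C)c(I)c2CC[C@@](C)(CCC=C(C)C)Oc12
F4 | step 6 | (2S)-5-iodo-2,8-dimethyl-2-(4-methylpent-3-en-1-yl)chroman-6-ol | Cc1cc(O)c(I)c2CC[C@](C)(CCC=C(C)C)Oc12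
F5 | step 6 | (2S)-6-(tert-butyldimethylsilyloxy)-5-iodo-2,8-dimethyl-2-(4-methylpent-3-en-1-yl)chroman | Cc1cc(O[Si](C)(C)C(C)(C)C)c(I)c2CC[C@](C)(CCC=C(C)C)Oc12
F6 | step 6 | (2S)-6-(tert-butyldimethylsilyloxy)-2,8-dimethyl-2-(4-methylpent-3-en-1-yl)-5-(4,4,5,5-tetramethyl-1,3,2-dioxaborolan-2-yl)chroman | Cc1cc(O[Si](C)(C)C(C)(C)C)c(B3OC(C)(C)C(C)(C)O3)c2CC[C@](C)(CCC=C(C)C)Oc12
F7 | step 3 | 1,2-dibromo-5-methoxy-3-methylbenzene | COc1cc(C)c(Br)c(Br)c1
F8 | step 3 | (3R)-1-(2-bromo-5-methoxy-3-methylphenyl)-3,7-dimethyloct-6-en-3-ol | COc1cc(C)c(Br)c(CC[C@](C)(O)CCC=C(C)C)c1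
F9 | step 3 | (2R)-6-methoxy-2,8-dimethyl-2-(4-methylpent-3-en-1-yl)chroman | COc1cc(C)c2O[C@](C)(CCC=C(C)C)CCc2c1
F10 | step 3 | (3S)-1-(2-bromo-5-methoxy-3-methylphenyl)-3,7-dimethyloct-6-en-3-ol | COc1cc(C)c(Br)c(CC[C@@](C)(O)CCC=C(C)C)c1
F11 | step 3 | (2S)-6-methoxy-2,8-dimethyl-2-(4-methylpent-3-en-1-yl)chroman | COc1cc(C)c2O[C@@](C)(CCC=C(C)C)CCc2c1
F12 | step 9 | 3,3′-[6,6′-bis(tert-butyldimethylsilyloxy)-2,2′,8,8′-tetramethyl-5,5′-bichroman-2,2′-diyl]dipropanal (one C2 R, one S) | O=CCC[C@@]1(C)CCc2c(c(C)cc(O[Si](C)(C)C(C)(C)C)c2-c2c(O[Si](C)(C)C(C)(C)C)cc(C)c3c2CC[C@@](C)(CCC=O)O3)O1
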